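Millimolar is the unit of the one number carried through this meeting, a level of target, and the flasks it concerns are these.

    starting material + target → side product (k1 = 770 M⁻¹ s⁻¹)
    catalyst intermediate C → free catalyst + target (k2 = 13 s⁻¹)
    catalyst intermediate B → by-product + catalyst intermediate C (k3 = 2.8 s⁻¹)
    starting material + catalyst intermediate A → catalyst intermediate B (k4 = 5200 M⁻¹ s⁻¹)
    reagent + free catalyst → catalyst intermediate A (k5 = 4500 M⁻¹ s⁻¹)

| setting | elm | cedar | alder | oak |
|---|---|---|---|---|
| starting material | 2.0 mM | 2.0 mM | 2.0 mM | 2.0 mM (fed, over 50.0 s) |
| reagent | 1.00 equiv | 1.00 equiv | 1.00 equiv | 1.00 equiv |
| free catalyst | 5 mol% | 5 mol% | 5 mol% | 5 mol% |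
| remark | one stirred flow tank at steady state, fed with the mixture as stated, mean residence time 50 s | a closed flask charged with all of it at once and left for 50 s | plug flow through a tube for 50 s, no back-mixing | a stirred flask in which starting material is dosed at a steady rate over 50.0 s without added volume, worked up at 50 s |
| time |  | 50 s | 50 s | 50 s |

- the set-up with the highest amount of target at the outlet or at the end, in percent of the starting material put in ("none" if the first two lie within 2 percentage points) (elm / cedar / alder / oak / none)
- amount of target at the outlet or at the end, in percent of the starting material put in, elm
- amount of target at the outlet or at the end, in percent of the starting material put in, cedar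
- amount of target at the outlet or at the end, in percent of the starting material put in, alder
- amount of target at the outlet or at the end, in percent of the starting material put in, oak

- percentages count the starting material that a species holds: one side product counts as two
- the stated concentrations are those of everything mixed, before any reaction; amounts are the same in each set-up
- the feed brings no volume worth counting
- run time (cedar): 50 s

**Minutes.** The kineticist noted that, with S for starting material and T for target, both routes consuming starting material carry the factor S: capture by catalyst intermediate A at 5200 M⁻¹ s⁻¹, attack by target at 770 M⁻¹ s⁻¹. With c = 0.100 mM of catalyst resting as catalyst intermediate A (its resting state), S cancels from their ratio, which leaves L = 0.675 mM, the target level at which target takes starting material as fast as the catalyst does. Each capture later yields one target and each attack destroys one, so target gained per starting material spent is (L−T)/(L+T). Integrated, the amount spent is 2L ln(L/(L−T)) − T, and time has dropped out.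

The process engineer applied this to oak. With reagent at its full charge, she reckoned, the steps after capture take 0.545 s per turn, so turning over at the feed pace of 0.0400 mM s⁻¹ ties up an estimated 21.8% of the catalyst outside catalyst intermediate A. She kept L whole, accepting that this errs high. Setting the amount spent to the charge and iterating on x = T/L gave x = 0.851, hence 28.7% for oak.

The kineticist objected that cedar and alder, which follow the same equations, begin with S above 0.353 mM, the level at which half of the catalyst sits in catalyst intermediate A. As a crude guess she proposed that share throughout, so L becomes 0.338 mM. Turning over the charge takes about 10.9 s, less than 50 s, so she spent the charge fully. The iteration gave x = 0.968, hence 16.3% for cedar and 16.3% for alder.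

The engineer added that elm holds one composition, so nothing is integrated. With S neglected and L whole, T/c₀ = (L−T)/(L+T), where c₀ is the charge of starting material, and the quadratic gives 0.434 mM, or 21.7%. The meeting ranked oak first.

The forecast gave 19% for elm, 16.5% for cedar, 16.5% for alder and 25.7% for oak, with oak best, since “Dosing keeps S low”, and it stands below the meeting's figures for elm and oak.

The simulation gives 18.7% for elm, 16.6% for cedar, 16.6% for alder and 25.3% for oak, with oak best.

In alder at 4.08 s, capture uses starting material 1.1 times as fast as target does, and the end holds 0.332 mM of target, less than L. In oak at 50.0 s, 84.0% of the catalyst is catalyst intermediate A, which scales L to 0.567 mM, and target stands at 0.506 mM.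

For alder with 12 mol% of free catalyst, L grows to 1.62 mM, and its half share 0.810 mM gives x = 0.804, or 32.6%. The computed flask gives 30.6%.

The rate constants come from no measurement.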